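**Assumption:** the target has no stereocentre and no stereogenic double bond, so the "single enantiomer" is the achiral compound itself. The stereocentres that appear in 5–7 are racemic and are erased in step 3.

## Retrosynthetic overview

1. Target 18 ⇐ diaryl ether 16 by cleavage of two methyl esters and one O-benzyl group.
2. Diaryl ether C–O bond ⇐ Pd-catalysed coupling of ring-A aryl triflate 10 with ring-B phenol 15.
3. Both arenes ⇐ one resorcylate, methyl 2-heptyl-4,6-dihydroxybenzoate 8. Ring A needs 4-O-methylation and triflation; ring B needs 4-O-MOM, 2-O-Bn, iodination next to the heptyl chain, Cu-methoxylation and MOM removal.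
4. 8 ⇐ key C–C bond: intermolecular Michael addition of dimethyl malonate 4 to (E)-undec-3-en-2-one 3, Dieckmann (Claisen) closure in the same flask, then Br2 aromatisation. Enone 3 ⇐ octanal 1 + acetonyl ylide 2.
5. Ring order: a single ring-forming event (step 2) builds the six-membered carbocycle, which is aromatised (step 3) and serves as both benzene rings; the two arenes are joined last through the ether oxygen.

## Route

Step 1
Reactants: 1 octanal; 2 1-(triphenyl-λ5-phosphanylidene)propan-2-one
Product: 3 (E)-undec-3-en-2-one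
Conditions: CH2Cl2, reflux, 16 h
Reagents that add atoms: none
Why: Wittig olefination with a stabilised acyl ylide gives the E-enone cleanly and avoids the self-condensation of a crossed aldol with an enolisable aldehyde.

Step 2
Reactants: 3 (E)-undec-3-en-2-one; 4 dimethyl malonate
Product: 6 methyl 2-heptyl-4,6-dioxocyclohexane-1-carboxylate, via Michael adduct 5 (not isolated)
Conditions: NaOMe (1.1 equiv), MeOH, reflux, 4 h; then aq. HCl to pH 3
Reagents that add atoms: none
Why: Intermolecular Michael addition of the malonate anion to the heptyl-bearing β-carbon forges the key C–C bond, and the methyl-ketone enolate of 5 then closes the ring by Claisen (Dieckmann) condensation onto one ester, driven by the stabilised β-diketone enolate; the two stereocentres form racemic and are erased in step 3.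

Step 3
Reactants: 6 methyl 2-heptyl-4,6-dioxocyclohexane-1-carboxylate
Product: 8 methyl 2-heptyl-4,6-dihydroxybenzoate, via bromo-dione 7 (not isolated)
Conditions: Br2 (1.0 equiv), DMF, 0 °C, 1 h; then 80 °C, 12 h
Reagents that add atoms: none
Why: α-Bromination of the cyclic 1,3-dione between the two ketones followed by thermal dehydrobromination and tautomerisation aromatises the ring, the classical Br2/DMF route to olivetol-type resorcylate esters.

Step 4
Reactants: 8 methyl 2-heptyl-4,6-dihydroxybenzoate
Product: 9 methyl 2-heptyl-6-hydroxy-4-methoxybenzoate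
Conditions: MeI (1.1 equiv), K2CO3 (1.2 equiv), acetone, reflux
Reagents that add atoms: iodomethane CI
Why: Williamson etherification is selective for the OH para to the ester because the ortho OH is hydrogen-bonded to the ester carbonyl and much less nucleophilic.

Step 5
Reactants: 9 methyl 2-heptyl-6-hydroxy-4-methoxybenzoate
Product: 10 methyl 2-heptyl-4-methoxy-6-{[(trifluoromethyl)sulfonyl]oxy}benzoate
Conditions: Tf2O (1.2 equiv), pyridine, CH2Cl2, 0 °C to rt
Reagents that add atoms: trifluoromethanesulfonic anhydride O=S(=O)(OS(=O)(=O)C(F)(F)F)C(F)(F)F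
Why: O-Sulfonylation of the salicylate phenol gives an aryl triflate that is activated for oxidative addition by the ortho ester.

Step 6
Reactants: 8 methyl 2-heptyl-4,6-dihydroxybenzoate
Product: 11 methyl 2-heptyl-6-hydroxy-4-(methoxymethoxy)benzoate
Conditions: MOMCl (1.1 equiv), i-Pr2NEt (1.5 equiv), CH2Cl2, 0 °C to rt
Reagents that add atoms: chloromethyl methyl ether COCCl
Why: O-Alkylation (MOM protection) occurs only at the non-chelated OH para to the ester, for the same reason as in step 4.

Step 7
Reactants: 11 methyl 2-heptyl-6-hydroxy-4-(methoxymethoxy)benzoate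
Product: 12 methyl 2-(benzyloxy)-6-heptyl-4-(methoxymethoxy)benzoate
Conditions: BnBr (1.3 equiv), K2CO3 (2 equiv), Bu4NI (cat.), DMF, 60 °C
Reagents that add atoms: benzyl bromide BrCc1ccccc1
Why: Williamson benzylation of the chelated phenol proceeds under these more forcing conditions, and the MOM acetal and ester are stable to carbonate.

Step 8
Reactants: 12 methyl 2-(benzyloxy)-6-heptyl-4-(methoxymethoxy)benzoate
Product: 13 methyl 6-(benzyloxy)-2-heptyl-3-iodo-4-(methoxymethoxy)benzoate
Conditions: NIS (1.1 equiv), CF3CO2H (10 mol%), MeCN, rt, dark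
Reagents that add atoms: N-iodosuccinimide O=C1CCC(=O)N1I
Why: Electrophilic aromatic iodination goes para to OBn and ortho to OMOM (next to the heptyl chain) because the other free position is shielded between two alkoxy groups, the same selectivity as halogenation of olivetol dialkyl ethers.

Step 9
Reactants: 13 methyl 6-(benzyloxy)-2-heptyl-3-iodo-4-(methoxymethoxy)benzoate
Product: 14 methyl 6-(benzyloxy)-2-heptyl-3-methoxy-4-(methoxymethoxy)benzoate
Conditions: MeOH (10 equiv), CuI (10 mol%), 3,4,7,8-tetramethyl-1,10-phenanthroline (20 mol%), Cs2CO3 (2 equiv), toluene, 110 °C, sealed tube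
Reagents that add atoms: methanol CO
Why: Cu-catalysed Ullmann-type C–O coupling of an aryl iodide with an aliphatic alcohol; methoxide exchange at the methyl ester is degenerate and the benzyl and MOM ethers are base-stable.

Step 10
Reactants: 14 methyl 6-(benzyloxy)-2-heptyl-3-methoxy-4-(methoxymethoxy)benzoate
Product: 15 methyl 6-(benzyloxy)-2-heptyl-4-hydroxy-3-methoxybenzoate
Conditions: conc. HCl (cat.), MeOH, 50 °C
Reagents that add atoms: none
Why: Acid-catalysed acetal exchange with methanol removes the MOM group while the benzyl ether, aryl methyl ether and hindered ester are untouched.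

Step 11
Reactants: 10 methyl 2-heptyl-4-methoxy-6-{[(trifluoromethyl)sulfonyl]oxy}benzoate; 15 methyl 6-(benzyloxy)-2-heptyl-4-hydroxy-3-methoxybenzoate
Product: 16 methyl 2-[5-(benzyloxy)-3-heptyl-2-methoxy-4-(methoxycarbonyl)phenoxy]-6-heptyl-4-methoxybenzoate
Conditions: Pd(OAc)2 (5 mol%), tBuXPhos (7.5 mol%), K3PO4 (2 equiv), toluene, 100 °C
Reagents that add atoms: none
Why: Buchwald-type Pd-catalysed diaryl ether synthesis (oxidative addition into the ortho-ester triflate, phenoxide exchange, C–O reductive elimination promoted by the bulky di-tert-butylbiarylphosphine), with a single free OH so the site of arylation is unambiguous.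

Step 12
Reactants: 16 methyl 2-[5-(benzyloxy)-3-heptyl-2-methoxy-4-(methoxycarbonyl)phenoxy]-6-heptyl-4-methoxybenzoate
Product: 17 2-[5-(benzyloxy)-4-carboxy-3-heptyl-2-methoxyphenoxy]-6-heptyl-4-methoxybenzoic acid
Conditions: KOH (10 equiv), DMSO/H2O 4:1, 100 °C; then aq. HCl, 0 °C
Reagents that add atoms: potassium hydroxide [K+].[OH-]
Why: Saponification of both 2,6-disubstituted methyl benzoates needs poorly solvated hydroxide in aqueous DMSO, and the benzyl, methyl and diaryl ethers are stable to base; keeping the O-benzyl group avoids an ortho phenoxide that would deactivate the ring-B ester.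

Step 13
Reactants: 17 2-[5-(benzyloxy)-4-carboxy-3-heptyl-2-methoxyphenoxy]-6-heptyl-4-methoxybenzoic acid
Product: 18 2-(4-carboxy-3-heptyl-5-hydroxy-2-methoxyphenoxy)-6-heptyl-4-methoxybenzoic acid
Conditions: H2 (1 atm), 10% Pd/C, EtOAc, rt
Reagents that add atoms: none
Why: Catalytic hydrogenolysis cleaves the benzyl ether under neutral conditions with no other reducible group present, so the salicylic acid is released without risk of decarboxylation.

## Compound list

1 | octanal | CCCCCCCC=O | starting material
2 | 1-(triphenyl-λ5-phosphanylidene)propan-2-one | CC(=O)C=P(c1ccccc1)(c1ccccc1)c1ccccc1 | starting material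
3 | (E)-undec-3-en-2-one | CCCCCCC/C=C/C(C)=O | intermediate
4 | dimethyl malonate | COC(=O)CC(=O)OC | starting material
5 | dimethyl 2-(2-oxoundecan-4-yl)propanedioate (racemic Michael adduct) | CCCCCCCC(CC(C)=O)C(C(=O)OC)C(=O)OC | intermediate (not isolated)
6 | methyl 2-heptyl-4,6-dioxocyclohexane-1-carboxylate (racemic; mainly present as its enol, methyl 6-heptyl-2-hydroxy-4-oxocyclohex-2-ene-1-carboxylate) | CCCCCCCC1CC(=O)CC(=O)C1C(=O)OC | intermediate
7 | methyl 3-bromo-6-heptyl-2,4-dioxocyclohexane-1-carboxylate (racemic) | CCCCCCCC1CC(=O)C(Br)C(=O)C1C(=O)OC | intermediate (not isolated)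
8 | methyl 2-heptyl-4,6-dihydroxybenzoate | CCCCCCCc1cc(O)cc(O)c1C(=O)OC | intermediate
9 | methyl 2-heptyl-6-hydroxy-4-methoxybenzoate | CCCCCCCc1cc(OC)cc(O)c1C(=O)OC | intermediate
10 | methyl 2-heptyl-4-methoxy-6-{[(trifluoromethyl)sulfonyl]oxy}benzoate | CCCCCCCc1cc(OC)cc(OS(=O)(=O)C(F)(F)F)c1C(=O)OC | intermediate
11 | methyl 2-heptyl-6-hydroxy-4-(methoxymethoxy)benzoate | CCCCCCCc1cc(OCOC)cc(O)c1C(=O)OC | intermediate
12 | methyl 2-(benzyloxy)-6-heptyl-4-(methoxymethoxy)benzoate | CCCCCCCc1cc(OCOC)cc(OCc2ccccc2)c1C(=O)OC | intermediate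
13 | methyl 6-(benzyloxy)-2-heptyl-3-iodo-4-(methoxymethoxy)benzoate | CCCCCCCc1c(I)c(OCOC)cc(OCc2ccccc2)c1C(=O)OC | intermediate
14 | methyl 6-(benzyloxy)-2-heptyl-3-methoxy-4-(methoxymethoxy)benzoate | CCCCCCCc1c(OC)c(OCOC)cc(OCc2ccccc2)c1C(=O)OC | intermediate
15 | methyl 6-(benzyloxy)-2-heptyl-4-hydroxy-3-methoxybenzoate | CCCCCCCc1c(OC)c(O)cc(OCc2ccccc2)c1C(=O)OC | intermediate
16 | methyl 2-[5-(benzyloxy)-3-heptyl-2-methoxy-4-(methoxycarbonyl)phenoxy]-6-heptyl-4-methoxybenzoate | CCCCCCCc1cc(OC)cc(Oc2cc(OCc3ccccc3)c(C(=O)OC)c(CCCCCCC)c2OC)c1C(=O)OC | intermediate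
17 | 2-[5-(benzyloxy)-4-carboxy-3-heptyl-2-methoxyphenoxy]-6-heptyl-4-methoxybenzoic acid | CCCCCCCc1cc(OC)cc(Oc2cc(OCc3ccccc3)c(C(=O)O)c(CCCCCCC)c2OC)c1C(=O)O | intermediate
18 | 2-(4-carboxy-3-heptyl-5-hydroxy-2-methoxyphenoxy)-6-heptyl-4-methoxybenzoic acid (achiral) | CCCCCCCc1cc(OC)cc(Oc2cc(O)c(C(=O)O)c(CCCCCCC)c2OC)c1C(=O)O | target

## Summary

Total step count: 13.

Longest linear sequence: 11 steps (1 → 2 → 3 → 6 → 7 → 8 → 9 → 10 → 11 → 12 → 13, from octanal); the ring-A branch (steps 4 and 5) joins at step 11.

Steps most likely to fail: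

**Step 11 (diaryl ether coupling).** The phenol is electron-poor and ortho-substituted, and the triflate can lose its sulfonyl group to phenoxide. The fallback sets out from 9 and 15 and comes back to the route at 17. It replaces the cross-coupling by an ester tether and an intramolecular SNAr. Compound 9 is saponified (KOH, DMSO/H2O, 90 °C) to 2-heptyl-6-hydroxy-4-methoxybenzoic acid F1. The free OH of 15 is acylated with F1 using (CF3CO)2O in toluene at rt to give the depside methyl 6-(benzyloxy)-2-heptyl-4-[(2-heptyl-6-hydroxy-4-methoxybenzoyl)oxy]-3-methoxybenzoate F2. K2CO3 in DMSO at 60–100 °C then triggers a Smiles rearrangement: the salicylate phenoxide attacks the ipso carbon para to the ring-B ester through a six-membered spiro intermediate and the carboxylate leaves. This gives 2-[5-(benzyloxy)-3-heptyl-2-methoxy-4-(methoxycarbonyl)phenoxy]-6-heptyl-4-methoxybenzoic acid F3. Saponification of its one remaining methyl ester under the step-12 conditions gives 17.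

**Step 9 (Cu-catalysed methoxylation).** The iodide is flanked on both sides, so coupling may be slow and hydrodeiodination may compete. The fallback sets out from 13 and comes back at 14. It makes the C–O bond by oxidation of an aryl-metal instead of coupling. Iodine–magnesium exchange with i-PrMgCl·LiCl (THF, −20 °C, hindered ester tolerated) is followed by a B(OMe)3 quench and H2O2/NaOH oxidation of the crude boronate. This gives the phenol methyl 6-(benzyloxy)-2-heptyl-3-hydroxy-4-(methoxymethoxy)benzoate F4, which is methylated (MeI, K2CO3, acetone) to 14.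

**Step 8 (regioselective iodination).** The route depends on attack next to the heptyl chain and not between the two oxygens. The fallback sets out from 8 and comes back at 14. It fixes the position of the new oxygen by mechanism. Elbs persulfate oxidation of 8 (K2S2O8, aq. NaOH/pyridine, 0 °C to rt, then warm dilute HCl to cleave the aryl sulfate) hydroxylates para to the chelated OH and gives methyl 2-heptyl-3,4,6-trihydroxybenzoate F5. MOMCl/i-Pr2NEt (1 equiv) caps the most acidic OH, para to the ester, giving methyl 2-heptyl-3,6-dihydroxy-4-(methoxymethoxy)benzoate F6. MeI/K2CO3 methylates the remaining non-chelated OH to give methyl 2-heptyl-6-hydroxy-3-methoxy-4-(methoxymethoxy)benzoate F7. Benzylation (BnBr, K2CO3, DMF, 60 °C) then gives 14.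

## Further compounds

F1 | step 11 | 2-heptyl-6-hydroxy-4-methoxybenzoic acid | CCCCCCCc1cc(OC)cc(O)c1C(=O)O
F2 | step 11 | methyl 6-(benzyloxy)-2-heptyl-4-[(2-heptyl-6-hydroxy-4-methoxybenzoyl)oxy]-3-methoxybenzoate | CCCCCCCc1cc(OC)cc(O)c1C(=O)Oc1cc(OCc2ccccc2)c(C(=O)OC)c(CCCCCCC)c1OC
F3 | step 11 | 2-[5-(benzyloxy)-3-heptyl-2-methoxy-4-(methoxycarbonyl)phenoxy]-6-heptyl-4-methoxybenzoic acid | CCCCCCCc1cc(OC)cc(Oc2cc(OCc3ccccc3)c(C(=O)OC)c(CCCCCCC)c2OC)c1C(=O)O
F4 | step 9 | methyl 6-(benzyloxy)-2-heptyl-3-hydroxy-4-(methoxymethoxy)benzoate | CCCCCCCc1c(O)c(OCOC)cc(OCc2ccccc2)c1C(=O)OC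
F5 | step 8 | methyl 2-heptyl-3,4,6-trihydroxybenzoate | CCCCCCCc1c(O)c(O)cc(O)c1C(=O)OC
F6 | step 8 | methyl 2-heptyl-3,6-dihydroxy-4-(methoxymethoxy)benzoate | CCCCCCCc1c(O)c(OCOC)cc(O)c1C(=O)OC
F7 | step 8 | methyl 2-heptyl-6-hydroxy-3-methoxy-4-(methoxymethoxy)benzoate | CCCCCCCc1c(OC)c(OCOC)cc(O)c1C(=O)OC
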